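The number I started from came from the east run: the readings of links fell from 92% at 0.625 d to 64% at 3.00 d. I read that fall as a first-order loss of links:

decay constant = 0.153 d⁻¹

| setting | south-west | east | theta | alpha | zeta | beta | delta |
|---|---|---|---|---|---|---|---|
| first end groups | 0.037 M | 0.037 M | 0.037 M | 0.037 M | 0.037 M | 0.037 M | 0.037 M |
| second end groups | 0.026 M | 0.42 M | 0.0400 M | 0.0800 M | 0.150 M | 0.300 M | 0.600 M |
| remark | run made earlier | run made earlier |  |  |  |  |  |
| time |  |  | 6.0 d | 6.0 d | 6.0 d | 6.0 d | 6.0 d |

| run | time / d | links / % |
|---|---|---|
| south-west | 0.208 | 10 |
| south-west | 0.625 | 23 |
| south-west | 1.04 | 30 |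
| south-west | 1.67 | 36 |
| south-west | 2.50 | 41 |
| south-west | 3.00 | 39 |
| east | 0.250 | 85 |
| east | 0.417 | 91 |
| east | 0.625 | 92 |
| east | 1.04 | 84 |
| east | 1.67 | 80 |
| east | 3.00 | 64 |

(readings scatter by 1.5 percentage points)

- the earlier runs were read with a standard deviation of 1.5 percentage points
- "hardly changes" means that all values lie within two and a half points (for a concentration: within two and a half percent of the largest)

1. [links] at the end for theta, alpha, zeta, beta, delta, in this order
2. how that number moves from the first to the last of them (falls all the way / rises, then falls / rises all the way / hardly changes / falls, then rises)

My first doubt was whether formation still blurred that fall. The first east reading gave a forming constant, with the step taken as pseudo-first-order in the large excess of second end groups: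

forming constant = 18.1 M⁻¹ d⁻¹

By 0.625 d that left 0.871% of the first end groups, so I let the fall stand as loss and assumed the same decay constant in each flask.

My first estimate had each link born at the start:

floor = 0.0148 M

The objection was that links are born late, and a late link has had less time to decay. So I reckoned the correction by itself. The mean birth lag is one over the forming constant times the mean second end groups, taken as the charge less half of the first end groups. The share gained is the decay constant times that lag:

alpha: 13.8%
zeta: 6.43%
delta: 1.45%

I called this share the lag gain. It gave 0.0168 M for alpha and 0.0150 M for delta.

The next objection concerned theta, where the first end groups, the limiting reagent, are charged nearly equal to the second. Its lag gain is 39.3%, but a second-order reckoning leaves 20.0% of the first end groups unlinked at the end: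

theta = floor × (1 + lag gain) × (1 − share left) = 0.0165 M

So I expected the row to rise and then fall, with a thin first step of 3.29 × 10⁻⁴ M.

The forecast read 0.0162 M, 0.0172 M, 0.016 M, 0.01545 M, 0.01524 M, rises, then falls, and it said of alpha that “formation is complete but later, giving the maximum”. Its alpha stands above mine.

The flask gave 0.0157 M, 0.0163 M, 0.0151 M, 0.0146 M, 0.0144 M: rises, then falls.

    first end groups + second end groups → links + released group (k = 0.861 M⁻¹ h⁻¹)
    links → over-reaction product (k = 0.00665 h⁻¹)

At the end, theta still held 14.3% of its first end groups, while alpha held 0.261%. The lag gains put alpha over delta by a factor of 1.12, and the flask's factor is 1.13. For zeta over delta, the lag gains give 1.05, and the flask gives 1.05.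

The earlier runs and the new flask are calculated with made-up constants; the scatter is artificial.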